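The constants used here are assumed; the rest is arithmetic.

You can't fit north-east or south-west with one first-order clock: the constant for the loss of E sinks as the run goes on.

| setting | north-east | south-west |
|---|---|---|
| E | 0.088 M | 0.088 M |
| J | 0.180 M | 0.260 M |
| time | 2.0 min | 2.0 min |

* part of the E that has reacted at the end, north-east
* part of the E that has reacted at the end, south-west
* what raising the concentration of J from its lowest to its highest value here does to the part of the E that has reacted (changes below 5 percentage points count as none) (it rises / it falls / no change)

- what has gone from E into another species counts as reacted, even if it can come back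
- run time (north-east): 2.0 min

    E + J → G + Z (k1 = 0.0524 M⁻¹ s⁻¹)
    J + G ⇌ J.G, settled at all times (K2 = 610 M⁻¹)
    G → D (k3 = 0.00208 s⁻¹)
    Z → Q (k4 = 0.00183 s⁻¹)
    E ⇌ X (K5 = 1.5, k5 = 0.00508 s⁻¹)

So reckon the rate constant, not the concentrations: take its start value, then two slowing factors. This is my own reckoning, north-east first.

1. Start. E is lost at a pseudo-first-order 0.871 min⁻¹. The step with J is faster than the step to X and carries 65.0% of that. Unslowed, 82.5% would react by the end.

2. Wear. Each E through the J step costs two J: one reacts, and one is held as J.G, with 110 J.G per free G at the charged J. I take the mean drop as half of the end drop. So 0.738 is the mean free J over its charge, the wear factor.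

3. Return. I take the unslowed ratio of X to E at mid-run, divided by 1.5, as the part of the forward step cancelled. That leaves a return factor of 0.676.

4. End. Each factor goes on its own term, so the mean constant is 0.624 min⁻¹, and 71.3% of the E reacts.

5. South-west. The start is 1.12 min⁻¹, the share 72.8%, the unslowed end 89.4%. The wear factor is 0.780, the return factor 0.625, the mean constant 0.828 min⁻¹. That gives 80.9%, a rise of 9.6 percentage points, more than the margin.

The forecast gives 70.6% and 79.2%, and it rises, on the ground that “each G formed ties up a second J almost completely”. Both its values stand lower than mine.

The simulation gives 71.3% and 80.2%: it rises, by 8.9 points, and the main reason for that gap between the flasks is their difference in the concentration of J.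

North-east is slowed, not stopped, with 55.7% of its J still free at the end. The wearing away of J is one part of the slowing: with J held, north-east reaches 78.8% instead of 71.3%. The wear factor prices this as 0.297 of accumulated loss, which lifts 71.3% to 78.7%. In south-west, 0.780 lifts 80.2% to 86.2%, and its run with J held stands at 86.7%.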